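The constants used here are those of an exercise, and the outcome is calculated.

Before you add precatalyst to speed this flask, reckon what the undissolved solid can still deliver.

    starting material + free enzyme ⇌ first complex (K1 = 96.2 M⁻¹, k1 = 800 M⁻¹ s⁻¹)
    first complex ⇌ loaded enzyme + first product (K2 = 0.027 M, k2 = 0.149 s⁻¹)
    second substrate + loaded enzyme ⇌ second complex (K3 = 127 M⁻¹, k3 = 135 M⁻¹ s⁻¹)
    second complex → free enzyme + target (k4 = 1.66 s⁻¹)
    solid substrate ⇌ starting material, rate k5*(cs5 - [starting material]) while solid is left; crystals form when [starting material] > cs5 (cs5 = 0.82 mM, k5 = 6.48 × 10⁻⁵ s⁻¹)
    second substrate + precatalyst → free enzyme + spent reagent (k6 = 7.27 × 10⁻⁴ M⁻¹ s⁻¹)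

solid substrate 13 mM; second substrate 15.6 mM; precatalyst 13 µM

- given per volume of solution although it is solid: solid substrate
- at the start none of the solid substrate is in solution
- what has only dissolved of solid substrate counts as not reacted
- charge of solid substrate (flask): 13 mM

1. the form that holds most of the catalyst when 20 % of the solid substrate are converted (what has only dissolved counts as not reacted) (first complex / second complex / loaded enzyme / precatalyst / free enzyme)
2. its share of the catalyst then
3. factor on the rate of making target when 20 % of the solid substrate are converted (what has only dissolved counts as not reacted) if second substrate is charged twice over
4. factor on the rate when 20 % of the solid substrate are converted (what has only dissolved counts as not reacted) if precatalyst is charged at 120 µM instead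

Take the two ends first. With c(starting material) at zero, the rate law of dissolving gives k5 times the solubility, 0.191 mM h⁻¹; call this the dissolution ceiling. The other end is capture by the catalyst. The return of first complex to starting material and free enzyme runs at 8.32 s⁻¹, much faster than its onward step at 0.149 s⁻¹, so its formation is a pre-equilibrium, and free enzyme captures starting material with the second-order constant K1 times k2, 14.3 M⁻¹ s⁻¹. Loaded enzyme takes up second substrate at 2.11 s⁻¹, faster than first complex goes on, so I take free enzyme as the resting state of the working round, with precatalyst outside it.

Now join the ends: dissolved starting material stands where dissolving equals capture, and the rate is the ceiling times N/(1+N). Here N is K1 times k2 times c(active enzyme), divided by k5.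

Active enzyme comes from the activation of precatalyst by second substrate. Second substrate as charged gives precatalyst a pseudo-first-order constant of 0.0408 h⁻¹, so at 28.1 h, when this flask reaches 20 % conversion, my reckoning leaves 31.8 % precatalyst. That gives N = 1.96, the capture number: capture over dissolving, per unit of dissolved starting material. The rate then stands at 66.2 % of the ceiling, and free enzyme holds 66.5 % of the catalyst, more than the precatalyst left.

Doubling second substrate, reckoned at that same moment, gives N = 2.59 and a factor of 1.09. With 120 µM precatalyst, I reckon that conversion at the ceiling rate, which takes 13.6 h, so N = 11.3 and the factor is 1.39.

The forecast names free enzyme at 63.5 %, with factors of 1.1 and 1.44, on the ground that “The cycle is limited by substrate capture”. Its share is lower than mine, and its factor for more precatalyst is higher.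

The simulation gives free enzyme at 63.5 %, precatalyst at 34.3 %, and factors of 1.09 and 1.43. From that free-enzyme share, the capture number of this flask reads 1.83, which puts the dissolution ceiling a factor of 1.55 above its rate. In the flask charged with 120 µM precatalyst, 9.23 times the charge, the rate rose by a factor of 1.43, less than that factor from the ceiling.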